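## Structural features

The target is a 2,3-dihydro-1,4-benzodioxine: a benzene ring (ring A) fused to a 1,4-dioxane ring (ring B). It carries a 4-hydroxy-3-methoxyphenyl group (ring C) on C2, a hydroxymethyl group on C3 and an (E)-2-carboxyvinyl chain on C6 of ring A. C2 and C3 are adjacent stereocentres, both R, with the aryl and hydroxymethyl groups trans on ring B. O1, which carries the benzylic C2, is bound to C8a and lies para to the C6 chain, whereas O4, which carries C3, is bound to C4a and lies meta to it; exchanging the two oxygens gives a constitutional isomer that is easily made by mistake. The fragile points are the benzylic C2–O1 aryl ether, which can ionise towards a para-quinone methide under acid or base once the para-hydroxyl of ring C is free, the oxidisable phenol, and the acrylic acid alkene, which rules out hydrogenolytic deprotection. The real difficulty is to fix at the same time which ring A oxygen is joined to which sp3 carbon and the absolute trans configuration, without passing through a benzylic cation. The key step uses two features: C8a and C4a, para and meta to C6, correspond to the hydroxyl-bearing and bromine-bearing carbons of a 3-bromo-4-hydroxyphenyl unit, and C2–C3 correspond to the two carbons of an aryl cis-epoxide whose benzylic carbon becomes C2.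

## Logic of the disconnections

15 to 14: the S–O bond of an aryl methanesulfonate on ring C is added retrosynthetically. The free para-hydroxyl is what makes C2–O1 labile and ring C electron-rich, so it stays masked by an acceptor group until the end. No skeletal simplification results, but every earlier step gains robustness. The forward step must cleave the sulfonate with hydroxide without harming the acrylate or C2, so it is placed last.

14 to 13: the O–CH2 bond of a methoxymethyl acetal on the C3 hydroxymethyl group. The primary oxygen must be blocked during the annulation so that only the C3 alkoxide can close ring B. An acetal is chosen because it cannot migrate to a neighbouring alkoxide, as an acyl or silyl group would. The forward acid hydrolysis must not ionise C2–O1, which the sulfonate still present on ring C secures.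

13 to 10 and 11: the Cα=Cβ bond of the acrylic acid. The chain is reduced to a formyl group, a small handle that is already present in a purchasable ring A fragment. The forward condensation, through 12, must give the E alkene and tolerate the sulfonate and the acetal.

10 to 7 and 8: the O1–C2 and O4–C4a bonds. These two bonds join ring A to the C2–C3 unit; cutting both removes ring B, splits the molecule into two fragments of similar size and writes the O1/O4 regiochemistry into the hydroxyl/bromine pattern of 8. The forward step, through 9, demands attack of the phenoxide at the benzylic epoxide carbon, clean inversion there, and closure by the C3 alkoxide only. Bookkeeping check: 7 is the cis (2R,3S) epoxide, and inversion at its benzylic carbon with retention at the other carbon does lead to (2R,3R)-10.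

7 to 6: the two C–O bonds of the oxirane. Both stereocentres are traced to one catalytic enantioselective oxygen transfer to a Z alkene, which removes all stereochemistry from the precursor. The forward step needs a geometrically pure Z alkene, high facial selectivity and no leakage to the trans-epoxide.

6 to 5: the O–CH2 bond of the acetal. This exposes the allylic alcohol, the natural product of an ester reduction. The forward alkylation must leave the Z alkene and the sulfonate untouched.

5 to 4: the two C–H bonds at C1 of the allylic alcohol (oxidation level change to the ester). The Z-enoate is the direct product of a Z-selective olefination. The forward hydride reduction must be a 1,2-reduction without Z to E isomerisation.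

4 to 2 and 3: the C=C bond. This leads back to an aromatic aldehyde and a two-carbon phosphonate. The forward olefination must be Z-selective under kinetic control and must not deprotonate the methanesulfonate.

2 to 1: the S–O bond of the sulfonate. This leads back to a cheap phenolic aldehyde. The forward sulfonylation is unproblematic.

## Other disconnections considered

Alternative 1: Cut: O1–C8a and O4–C4a, but with ring A taken back to a cyclohexane-1,3-dione, so that the fragments are the diazo dione A2 and the carbinol acetonide A3. Forward key step: Rh2(OAc)4 (divalent rhodium) would turn A2 into a carbenoid that inserts into the benzylic O–H bond of A3 (O1–C8a). TsOH added to the same flask would then remove the acetonide and condense the C3 hydroxyl with one ring carbonyl (O4–C4a), giving the dioxene A1 as both C6 epimers.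
- In its favour: the carbenoid carbon is flanked by two equivalent carbonyls and the ester carbon lies on the mirror plane of A2, so O1 must end para to the future C6 substituent. Neither C2–O nor C3–O is broken, so both stereocentres come from A3 with retention. The C6 epimers merge on aromatisation.
- Against it here: A1 is a cyclohexenone, not an arene. The C8 oxygen, absent from the target, must be removed and the ring dehydrogenated, and the C6 ester must be reduced and homologated. The benzyl ether on ring C cannot be hydrogenolysed once the acrylic alkene is present. The TsOH stage exposes an electron-rich benzylic ether to acid, and A2 is a diazo compound.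
- Comparison: on structure it is the better plan for regiochemistry, since symmetry settles what the chosen annulation must earn through a selective epoxide opening. On mechanism it is the equal or the better for stereochemical fidelity (two retentions against one inversion that must stay SN2). On step economy it is clearly worse: A3 with its two stereocentres must be built separately and several redox and homologation steps follow A1, whereas 10 is three steps from the target.

Alternative 2: Cut: only C3–O4, with O1–C2 already in place in the open-chain hydroxy tosylate A5. Forward key step: K2CO3 in methanol would close the C3 alkoxide of A5 onto the tosylate carbon to give a terminal epoxide. The neighbouring phenoxide would open it at C3 (6-exo-tet, inversion), forming C3–O4 and ring B and releasing the hydroxymethyl group of A4.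
- In its favour: no transition metal is needed and the closure is a Baldwin-favoured SN2 process. A4 already has the free primary alcohol, so the acetal removal of the chosen route is saved, which is better. The erythro array of A5 maps onto a trans-epoxy alcohol from Sharpless epoxidation of an E-allylic alcohol, a substrate class at least as dependable in enantioselectivity as (salen)MnCl catalysis on a Z alkene, which is equal or better.
- Against it here: two SN2 inversions in sequence (the benzylic one that builds A5, then C3) must both stay clean. The catechol partner needs its hydroxyls differentiated so that the one para to the formyl group becomes O1. A selective primary tosylation is required. Carbonate in methanol may also open the terminal epoxide intermolecularly or attack the aryl sulfonate.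
- Comparison: on structure, regiochemistry rests on protecting-group differentiation and not on the built-in hydroxyl/bromine pair of 8, a weaker guarantee. On mechanism it is stereospecific like the chosen plan, but with one more inversion to police. On step economy it is roughly equal overall (one deprotection saved, differentiation and tosylation added), but less convergent because ring B is closed in a separate operation.

Alternative 3: Cut: only O1–C2, with C3–O4 already in place in the open carbinol A7 (either configuration at C2). Forward key step: aqueous TsOH would ionise the benzylic carbinol of A7 to a para-quinone methide of ring C. The catechol hydroxyl para to the masked formyl group would add to it (O1–C2, six-membered closure), and the dioxolane would be hydrolysed in the same operation to give A6.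
- In its favour: it is stereoconvergent, so the C2 configuration of A7 is irrelevant. A6 has the free phenol and the free primary alcohol, so a single Doebner condensation would reach the target; this is the shortest endgame of all plans and better than the chosen route. No metal is used.
- Against it here: the trans outcome would rest on thermodynamic and conformational preference in an addition to a planar intermediate, not on a stereospecific event, so some cis isomer has to be expected. The absolute configuration rests on C3 alone, which in the usual ketone precursors of A7 is alpha to a carbonyl and prone to racemise, so a separate asymmetric entry is needed. Regiochemistry again depends on which catechol oxygen was alkylated earlier.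
- Comparison: on structure it is equal for ring construction but weaker in regiochemical and absolute stereochemical security. On mechanism it works through the very cation that the chosen plan suppresses, an advantage for convergence and a disadvantage for diastereomeric purity. On step economy it is better after the key step and probably equal overall once an enantioselective preparation of A7 is counted.

Key step: step 6

Assumption: the facial selectivity of the (S,S)-configured (salen)MnCl catalyst on the Z alkene 6 is taken to follow that of other cis-β-substituted styrenes (benzylic carbon S); if it were opposite, the (R,R)-catalyst would be used.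

## Route

Step 1
Reactants: 1 vanillin (4-hydroxy-3-methoxybenzaldehyde)
Product: 2 4-formyl-2-methoxyphenyl methanesulfonate
Conditions: MsCl, Et3N, CH2Cl2, 0 °C to rt
Reagents that add atoms: methanesulfonyl chloride, CS(=O)(=O)Cl
Why: O-sulfonylation of a phenol; the sulfonate should survive the amide base, hydride, hypochlorite and carbonate used later and turns the para oxygen of ring C from a donor into an acceptor, which the key step needs.

Step 2
Reactants: 2 4-formyl-2-methoxyphenyl methanesulfonate; 3 methyl bis(2,2,2-trifluoroethyl)phosphonoacetate
Product: 4 methyl (Z)-3-[3-methoxy-4-(methylsulfonyloxy)phenyl]prop-2-enoate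
Conditions: 3, KN(SiMe3)2, 18-crown-6, THF, −78 °C; then 2, −78 °C
Reagents that add atoms: none
Why: Still–Gennari olefination; the trifluoroethyl phosphonate anion adds and eliminates under kinetic control, which should give the Z-enoate with high selectivity for an aromatic aldehyde. The anion is preformed with a slight deficit of base so that no free amide can deprotonate the methanesulfonate.

Step 3
Reactants: 4 methyl (Z)-3-[3-methoxy-4-(methylsulfonyloxy)phenyl]prop-2-enoate
Product: 5 4-[(Z)-3-hydroxyprop-1-en-1-yl]-2-methoxyphenyl methanesulfonate
Conditions: i-Bu2AlH, CH2Cl2, −78 °C; aq. potassium sodium tartrate (KNaC4H4O6)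
Reagents that add atoms: none
Why: 1,2-reduction of an α,β-unsaturated ester by an aluminium hydride; at low temperature the Z geometry and the aryl sulfonate should be untouched.

Step 4
Reactants: 5 4-[(Z)-3-hydroxyprop-1-en-1-yl]-2-methoxyphenyl methanesulfonate
Product: 6 2-methoxy-4-[(Z)-3-(methoxymethoxy)prop-1-en-1-yl]phenyl methanesulfonate
Conditions: MOMCl, i-Pr2NEt, CH2Cl2, 0 °C to rt
Reagents that add atoms: chloromethyl methyl ether, COCCl
Why: O-alkylation of the primary alcohol to a methoxymethyl acetal; the acetal is inert to hypochlorite, carbonate and copper and, unlike an ester or silyl ether, cannot migrate to the neighbouring alkoxide set free in the key step.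

Step 5
Reactants: 6 2-methoxy-4-[(Z)-3-(methoxymethoxy)prop-1-en-1-yl]phenyl methanesulfonate
Product: 7 (2R,3S)-2-[(methoxymethoxy)methyl]-3-[3-methoxy-4-(methylsulfonyloxy)phenyl]oxirane (cis)
Conditions: (S,S)-(salen)MnCl, i.e. [(S,S)-N,N′-bis(3,5-di-tert-butylsalicylidene)cyclohexane-1,2-diaminato]manganese chloride (trivalent manganese, 5 mol%), 4-phenylpyridine N-oxide, aq. NaOCl (pH 11.3, Na2HPO4), CH2Cl2, 0 °C
Reagents that add atoms: sodium hypochlorite, [Na+].[O-]Cl
Why: Jacobsen epoxidation, for which aryl-conjugated cis-disubstituted alkenes are the best substrate class. Both stereocentres are set by the catalyst in one oxygen transfer (the S,S ligand should deliver oxygen to the face that makes the benzylic carbon S, hence 2R,3S), and the cis relation comes from the Z alkene. The N-oxide ligand and the acceptor-substituted ring should limit bond rotation in the radical intermediate and thus trans-epoxide formation.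

Step 6
Reactants: 7 (2R,3S)-2-[(methoxymethoxy)methyl]-3-[3-methoxy-4-(methylsulfonyloxy)phenyl]oxirane; 8 3-bromo-4-hydroxybenzaldehyde
Product: 10 4-[(2R,3R)-6-formyl-3-[(methoxymethoxy)methyl]-2,3-dihydro-1,4-benzodioxin-2-yl]-2-methoxyphenyl methanesulfonate, via ring-opened bromoaryl ether alcohol 9 (not isolated)
Conditions: Cs2CO3, CuI (10 mol%), 1,10-phenanthroline (20 mol%), DMF, 90 °C then 110 °C, N2
Reagents that add atoms: none
Why: The caesium phenoxide of 8 opens the cis-epoxide of 7 at the benzylic carbon by backside SN2 attack, forming O1–C2 and releasing the C3 alkoxide 9. The CuI/1,10-phenanthroline complex (monovalent copper) then binds this alkoxide and couples it with the adjacent C–Br carbon by oxidative addition and reductive elimination, forming O4–C4a; the closest known reaction type is the tandem opening of epoxides by 2-halophenols followed by intramolecular Ullmann O-arylation to 2,3-dihydro-1,4-benzodioxines. Ring B is closed in this second event as a six-membered ring by intramolecular ipso-substitution at the aryl carbon (formally 6-exo), which should outrun any intermolecular coupling. The new stereocentre C2 is substrate-controlled: it arises by inversion of the 3S epoxide carbon, while C3 keeps the configuration of the 2R epoxide carbon because its C–O bond is never broken, and one inversion on a cis-epoxide gives the threo ether and hence the trans (2R,3R) ring. Regioselectivity of the opening is needed and is secured by benzylic activation of C2 together with inductive deactivation of the other epoxide carbon by the adjacent CH2OMOM group. Stereospecificity is needed and is secured by the methanesulfonate on ring C, which removes the para donor that would otherwise allow ionisation. The O1/O4 assignment needs no selectivity of its own, because in 8 the phenolic oxygen is para and the bromine meta to the formyl group, and the acetal on the primary oxygen leaves the C3 alkoxide as the only nucleophile for closure.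

Step 7
Reactants: 10 4-[(2R,3R)-6-formyl-3-[(methoxymethoxy)methyl]-2,3-dihydro-1,4-benzodioxin-2-yl]-2-methoxyphenyl methanesulfonate; 11 malonic acid
Product: 13 (E)-3-[(2R,3R)-3-[(methoxymethoxy)methyl]-2-[3-methoxy-4-(methylsulfonyloxy)phenyl]-2,3-dihydro-1,4-benzodioxin-6-yl]prop-2-enoic acid, via arylidenemalonic acid 12 (not isolated)
Conditions: 11, pyridine, piperidine (cat.), 90 °C; then dilute HCl, 0 °C
Reagents that add atoms: none
Why: Knoevenagel condensation in the Doebner modification; the arylidenemalonic acid decarboxylates in hot pyridine to the thermodynamically preferred E-acrylic acid. The sulfonate, the acetal and both stereocentres should be inert to the amine bases.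

Step 8
Reactants: 13 (E)-3-[(2R,3R)-3-[(methoxymethoxy)methyl]-2-[3-methoxy-4-(methylsulfonyloxy)phenyl]-2,3-dihydro-1,4-benzodioxin-6-yl]prop-2-enoic acid
Product: 14 (E)-3-[(2R,3R)-3-(hydroxymethyl)-2-[3-methoxy-4-(methylsulfonyloxy)phenyl]-2,3-dihydro-1,4-benzodioxin-6-yl]prop-2-enoic acid
Conditions: 6 M HCl, THF, 45 °C
Reagents that add atoms: none
Why: Acid hydrolysis of the methoxymethyl acetal. It is run before the sulfonate is removed so that ring C is still electron-poor and the benzylic C2–O1 bond cannot ionise; the aqueous medium avoids esterification of the acid.

Step 9
Reactants: 14 (E)-3-[(2R,3R)-3-(hydroxymethyl)-2-[3-methoxy-4-(methylsulfonyloxy)phenyl]-2,3-dihydro-1,4-benzodioxin-6-yl]prop-2-enoic acid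
Product: 15 (E)-3-[(2R,3R)-2-(4-hydroxy-3-methoxyphenyl)-3-(hydroxymethyl)-2,3-dihydro-1,4-benzodioxin-6-yl]prop-2-enoic acid
Conditions: 2 M NaOH aq., THF, 55 °C, N2 (degassed); then 1 M HCl, 0 °C
Reagents that add atoms: none
Why: Hydroxide cleavage of the aryl methanesulfonate at the S–O bond, which leaves the phenolic oxygen on ring C; the carboxylate should resist conjugate addition. Any reversible quinone-methide opening at C2 should re-close mainly to the more stable trans ring, because C3 is untouched.

## Compound list

1 | vanillin (4-hydroxy-3-methoxybenzaldehyde) | COc1cc(C=O)ccc1O | starting material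
2 | 4-formyl-2-methoxyphenyl methanesulfonate | COc1cc(C=O)ccc1OS(C)(=O)=O | intermediate
3 | methyl bis(2,2,2-trifluoroethyl)phosphonoacetate | COC(=O)CP(=O)(OCC(F)(F)F)OCC(F)(F)F | starting material
4 | methyl (Z)-3-[3-methoxy-4-(methylsulfonyloxy)phenyl]prop-2-enoate | COC(=O)/C=C\c1ccc(OS(C)(=O)=O)c(OC)c1 | intermediate
5 | 4-[(Z)-3-hydroxyprop-1-en-1-yl]-2-methoxyphenyl methanesulfonate | OC/C=C\c1ccc(OS(C)(=O)=O)c(OC)c1 | intermediate
6 | 2-methoxy-4-[(Z)-3-(methoxymethoxy)prop-1-en-1-yl]phenyl methanesulfonate | COCOC/C=C\c1ccc(OS(C)(=O)=O)c(OC)c1 | intermediate
7 | (2R,3S)-2-[(methoxymethoxy)methyl]-3-[3-methoxy-4-(methylsulfonyloxy)phenyl]oxirane (cis) | COc1cc([C@@H]2O[C@@H]2COCOC)ccc1OS(C)(=O)=O | intermediate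
8 | 3-bromo-4-hydroxybenzaldehyde | O=Cc1ccc(O)c(Br)c1 | starting material
9 | 4-[(1R,2R)-1-(2-bromo-4-formylphenoxy)-2-hydroxy-3-(methoxymethoxy)propyl]-2-methoxyphenyl methanesulfonate (present as its caesium alkoxide, not isolated) | COc1cc([C@@H](Oc2ccc(C=O)cc2Br)[C@H](O)COCOC)ccc1OS(C)(=O)=O | intermediate
10 | 4-[(2R,3R)-6-formyl-3-[(methoxymethoxy)methyl]-2,3-dihydro-1,4-benzodioxin-2-yl]-2-methoxyphenyl methanesulfonate | COc1cc([C@H]2Oc3ccc(C=O)cc3O[C@@H]2COCOC)ccc1OS(C)(=O)=O | intermediate
11 | malonic acid | OC(=O)CC(=O)O | starting material
12 | 2-[[(2R,3R)-3-[(methoxymethoxy)methyl]-2-[3-methoxy-4-(methylsulfonyloxy)phenyl]-2,3-dihydro-1,4-benzodioxin-6-yl]methylidene]propanedioic acid (not isolated) | COc1cc([C@H]2Oc3ccc(C=C(C(=O)O)C(=O)O)cc3O[C@@H]2COCOC)ccc1OS(C)(=O)=O | intermediate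
13 | (E)-3-[(2R,3R)-3-[(methoxymethoxy)methyl]-2-[3-methoxy-4-(methylsulfonyloxy)phenyl]-2,3-dihydro-1,4-benzodioxin-6-yl]prop-2-enoic acid | COc1cc([C@H]2Oc3ccc(/C=C/C(=O)O)cc3O[C@@H]2COCOC)ccc1OS(C)(=O)=O | intermediate
14 | (E)-3-[(2R,3R)-3-(hydroxymethyl)-2-[3-methoxy-4-(methylsulfonyloxy)phenyl]-2,3-dihydro-1,4-benzodioxin-6-yl]prop-2-enoic acid | COc1cc([C@H]2Oc3ccc(/C=C/C(=O)O)cc3O[C@@H]2CO)ccc1OS(C)(=O)=O | intermediate
15 | (E)-3-[(2R,3R)-2-(4-hydroxy-3-methoxyphenyl)-3-(hydroxymethyl)-2,3-dihydro-1,4-benzodioxin-6-yl]prop-2-enoic acid | COc1cc([C@H]2Oc3ccc(/C=C/C(=O)O)cc3O[C@@H]2CO)ccc1O | target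

## Step count and least certain steps

Total step count: 9. Longest linear sequence: 9 steps (1 to 15); 3, 8 and 11 are purchased and enter in steps 2, 6 and 7.

Step 6 (key step). The most likely failure is a slow opening of the hindered cis-epoxide, because the phenoxide of 8 is weakened by its para-formyl group and crowded by the ortho-bromine. At the temperature then required, the attack may lose regiocontrol, or the aryl group may migrate from O1 to the C3 oxygen through a spiro Meisenheimer intermediate (a Smiles-type shift that the para-formyl acceptor makes possible) before copper closes the ring. Both processes would exchange the two ring oxygens. The fallback sets out from 8 and 7 and returns to the route at 10. The formyl group of 8 is first masked with ethylene glycol (TsOH cat., toluene, Dean–Stark) as 2-bromo-4-(1,3-dioxolan-2-yl)phenol F1, whose phenoxide is more nucleophilic and carries no acceptor that could support aryl migration. The same Cs2CO3, CuI, 1,10-phenanthroline annulation with 7, which should then run at lower temperature, would give 4-[(2R,3R)-6-(1,3-dioxolan-2-yl)-3-[(methoxymethoxy)methyl]-2,3-dihydro-1,4-benzodioxin-2-yl]-2-methoxyphenyl methanesulfonate F2. Brief treatment with dilute HCl in acetone/water at rt should hydrolyse the aryl dioxolane, leaving the methoxymethyl ether in place, and give 10.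

Step 5. The most likely failure is incomplete stereospecificity, that is, bond rotation in the radical intermediate leading to trans-epoxide, or insufficient facial selectivity on this particular allylic ether. Trans-epoxide would be carried into the cis-benzodioxane. The fallback sets out from 5 (step 4 is postponed) and returns at 7. Sharpless asymmetric epoxidation of the Z-allylic alcohol (Ti(OiPr)4, D-(−)-diisopropyl tartrate, t-BuOOH, 4 Å molecular sieves, CH2Cl2, −20 °C) is a concerted, hydroxyl-directed oxygen transfer that cannot leak to the trans isomer. It should give [(2R,3S)-3-[3-methoxy-4-(methylsulfonyloxy)phenyl]oxiran-2-yl]methanol F3. Z-allylic alcohols react more slowly and less selectively than E ones, so enrichment by crystallisation may be needed. Alkylation with MOMCl and i-Pr2NEt then gives 7.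

Step 9. The most likely failure is retro-oxa-Michael opening of ring B through a para-quinone methide once the phenoxide of ring C exists in warm alkali. This would cause partial epimerisation at C2 or capture by solvent; air oxidation of the phenoxide is a further risk. The fallback sets out from 13 and returns at 15, reversing the order of the two deprotections so that the target is never heated in base. LiN(iPr)2 in excess (THF, −78 °C) should deprotonate the sulfonyl methyl group and expel the phenoxide by loss of sulfene. After an acidic quench this gives (E)-3-[(2R,3R)-2-(4-hydroxy-3-methoxyphenyl)-3-[(methoxymethoxy)methyl]-2,3-dihydro-1,4-benzodioxin-6-yl]prop-2-enoic acid F4. The acetal is then hydrolysed with 3 M HCl in THF at 40 °C to give 15. Ionisation of C2–O1 in acid requires protonation of the weakly basic aryl ether oxygen, and any re-closure would again favour the trans ring.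

Step 7. The most likely failure is aminolysis of the aryl methanesulfonate by piperidine during prolonged heating, or incomplete decarboxylation that leaves 12 in the product. The fallback sets out from 10 and returns at 14 with the same number of steps. Wittig olefination with Ph3P=CHCO2t-Bu (toluene, 80 °C), a stabilised ylide that should be E-selective, would give tert-butyl (E)-3-[(2R,3R)-3-[(methoxymethoxy)methyl]-2-[3-methoxy-4-(methylsulfonyloxy)phenyl]-2,3-dihydro-1,4-benzodioxin-6-yl]prop-2-enoate F5. Treatment with 6 M HCl in THF at 45 °C should then cleave the tert-butyl ester and the methoxymethyl acetal in one operation to give 14.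

## Further compounds

F1 | step 6 | 2-bromo-4-(1,3-dioxolan-2-yl)phenol | Oc1ccc(C2OCCO2)cc1Br
F2 | step 6 | 4-[(2R,3R)-6-(1,3-dioxolan-2-yl)-3-[(methoxymethoxy)methyl]-2,3-dihydro-1,4-benzodioxin-2-yl]-2-methoxyphenyl methanesulfonate | COc1cc([C@H]2Oc3ccc(C4OCCO4)cc3O[C@@H]2COCOC)ccc1OS(C)(=O)=O
F3 | step 5 | [(2R,3S)-3-[3-methoxy-4-(methylsulfonyloxy)phenyl]oxiran-2-yl]methanol | COc1cc([C@@H]2O[C@@H]2CO)ccc1OS(C)(=O)=O
F4 | step 9 | (E)-3-[(2R,3R)-2-(4-hydroxy-3-methoxyphenyl)-3-[(methoxymethoxy)methyl]-2,3-dihydro-1,4-benzodioxin-6-yl]prop-2-enoic acid | COc1cc([C@H]2Oc3ccc(/C=C/C(=O)O)cc3O[C@@H]2COCOC)ccc1O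
F5 | step 7 | tert-butyl (E)-3-[(2R,3R)-3-[(methoxymethoxy)methyl]-2-[3-methoxy-4-(methylsulfonyloxy)phenyl]-2,3-dihydro-1,4-benzodioxin-6-yl]prop-2-enoate | COc1cc([C@H]2Oc3ccc(/C=C/C(=O)OC(C)(C)C)cc3O[C@@H]2COCOC)ccc1OS(C)(=O)=O
A1 | alternative 1 | methyl (2R,3R)-2-[4-(benzyloxy)-3-methoxyphenyl]-3-(hydroxymethyl)-8-oxo-2,3,5,6,7,8-hexahydro-1,4-benzodioxine-6-carboxylate (both C6 epimers) | COc1cc([C@H]2OC3=C(O[C@@H]2CO)CC(C(=O)OC)CC3=O)ccc1OCc1ccccc1
A2 | alternative 1 | methyl 4-diazo-3,5-dioxocyclohexane-1-carboxylate | COC(=O)C1CC(=O)C(=[N+]=[N-])C(=O)C1
A3 | alternative 1 | (R)-[4-(benzyloxy)-3-methoxyphenyl][(4R)-2,2-dimethyl-1,3-dioxolan-4-yl]methanol | COc1cc([C@@H](O)[C@H]2COC(C)(C)O2)ccc1OCc1ccccc1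
A4 | alternative 2 | 4-[(2R,3R)-6-formyl-3-(hydroxymethyl)-2,3-dihydro-1,4-benzodioxin-2-yl]-2-methoxyphenyl methanesulfonate | COc1cc([C@H]2Oc3ccc(C=O)cc3O[C@@H]2CO)ccc1OS(C)(=O)=O
A5 | alternative 2 | 4-[(1R,2S)-1-(4-formyl-2-hydroxyphenoxy)-2-hydroxy-3-[(4-methylphenyl)sulfonyloxy]propyl]-2-methoxyphenyl methanesulfonate | COc1cc([C@@H](Oc2ccc(C=O)cc2O)[C@@H](O)COS(=O)(=O)c2ccc(C)cc2)ccc1OS(C)(=O)=O
A6 | alternative 3 | (2R,3R)-2-(4-hydroxy-3-methoxyphenyl)-3-(hydroxymethyl)-2,3-dihydro-1,4-benzodioxine-6-carbaldehyde | COc1cc([C@H]2Oc3ccc(C=O)cc3O[C@@H]2CO)ccc1O
A7 | alternative 3 | (2R)-2-[5-(1,3-dioxolan-2-yl)-2-hydroxyphenoxy]-1-(4-hydroxy-3-methoxyphenyl)propane-1,3-diol (both C1 epimers) | COc1cc(C(O)[C@@H](CO)Oc2cc(C3OCCO3)ccc2O)ccc1O
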